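**Retrosynthetic overview**
- Target ⇒ its tetra-O-benzyl ether (global hydrogenolysis last); both OMe groups are carried through from the start.
- Flavone pyranone (formed last) ⇒ biaryl isoflavone aldehyde + 2-hydroxy-4,6-bis(benzyloxy)acetophenone (aldol / oxa-Michael / dehydrogenation in one pot).
- Isoflavone pyranone (formed second) ⇒ 3-aryl-2-hydroxydeoxybenzoin + one carbon (DMF-DMA); the single free OH fixes the 8-aryl linkage.
- Key disconnection: the biaryl C8–C3' bond between two innately nucleophilic arene carbons ⇒ chelated phenol (ortho C–H donor) + aryllead triacetate (aryl cation equivalent made from a boronic acid), joined by ligand coupling.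
- Phenol partner ⇒ phloroglucinol + 4-methoxyphenylacetic acid (Friedel–Crafts), then selective dibenzylation. Order: biaryl bond, isoflavone ring C, flavone ring C.

Assumption: the SMILES holds no stereocentre and no configured axis, so the biaryl axis is treated as not configurationally fixed and no stereo-defining step is needed; the formyl boronic acid and the dibenzyl acetophenone used below are taken as catalogue chemicals.

**Step 1**
Reactants: 1 phloroglucinol; 2 4-methoxyphenylacetic acid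
Product: 3 1-(2,4,6-trihydroxyphenyl)-2-(4-methoxyphenyl)ethan-1-one
Conditions: BF3·OEt2 (neat, 6 equiv), 80 °C, 2 h; then aq NaOAc, 0 °C
Reagents that add atoms: none
Why: Friedel–Crafts (Nencki-type) C-acylation of the very nucleophilic phloroglucinol by the BF3-activated acid stops at monoacylation because the product is held as a deactivated BF2 chelate of the ortho-hydroxy ketone, and no stereocentre is formed.

**Step 2**
Reactants: 3 1-(2,4,6-trihydroxyphenyl)-2-(4-methoxyphenyl)ethan-1-one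
Product: 4 1-[2,4-bis(benzyloxy)-6-hydroxyphenyl]-2-(4-methoxyphenyl)ethan-1-one
Conditions: BnBr (2.05 equiv), K2CO3 (2.2 equiv), DMF, 0 °C to rt, 12 h
Reagents that add atoms: benzyl bromide, BrCc1ccccc1
Why: Williamson etherification under weak base alkylates the 4-OH and one ortho-OH, while the last ortho-OH is locked in a strong hydrogen bond to the ketone and stays free, so exactly one phenol is left to direct steps 3 and 4; no stereocentre is formed.

**Step 3**
Reactants: 4 1-[2,4-bis(benzyloxy)-6-hydroxyphenyl]-2-(4-methoxyphenyl)ethan-1-one; 5 (5-formyl-2-methoxyphenyl)boronic acid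
Product: 7 3-[4,6-bis(benzyloxy)-2-hydroxy-3-[2-(4-methoxyphenyl)acetyl]phenyl]-4-methoxybenzaldehyde, via aryllead triacetate 6 (not isolated)
Conditions: 5 (1.4 equiv), Pb(OAc)4 (1.3 equiv), Hg(OAc)2 (10 mol %), CHCl3, 40 °C, 1 h, then rt, 12 h; then 4 (1.0 equiv), pyridine (4 equiv), CHCl3, 60 °C, 4 h
Reagents that add atoms: none
Why: Pinhey arylation, in which boron-to-lead exchange turns the innately nucleophilic anisole carbon ortho to OMe into an aryl cation equivalent on tetravalent lead and ligand coupling on lead then delivers that aryl group to the only open carbon ortho to the lead-bound phenol oxygen of 4 (C5, also innately nucleophilic), with lead leaving in the divalent state; the new tri-ortho-substituted axis carries no defined configuration and no stereocentre is formed.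

**Step 4**
Reactants: 7 3-[4,6-bis(benzyloxy)-2-hydroxy-3-[2-(4-methoxyphenyl)acetyl]phenyl]-4-methoxybenzaldehyde
Product: 9 3-[5,7-bis(benzyloxy)-3-(4-methoxyphenyl)-4-oxo-4H-chromen-8-yl]-4-methoxybenzaldehyde, via enaminone 8 (not isolated)
Conditions: Me2NCH(OMe)2 (3 equiv), toluene, 95 °C, 4 h; then AcOH, 60 °C, 1 h
Reagents that add atoms: N,N-dimethylformamide dimethyl acetal (DMF-DMA), COC(OC)N(C)C
Why: enaminone formation at the activated benzylic methylene followed by intramolecular addition–elimination of the single free phenol (loss of Me2NH) is the standard deoxybenzoin-to-isoflavone ring closure and, with only one OH available, can give only the 8-aryl isomer, while the non-enolisable aldehyde is untouched; no stereocentre is formed.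

**Step 5**
Reactants: 9 3-[5,7-bis(benzyloxy)-3-(4-methoxyphenyl)-4-oxo-4H-chromen-8-yl]-4-methoxybenzaldehyde; 10 1-[2,4-bis(benzyloxy)-6-hydroxyphenyl]ethan-1-one
Product: 13 5,7-bis(benzyloxy)-8-[5-(5,7-bis(benzyloxy)-4-oxo-4H-chromen-2-yl)-2-methoxyphenyl]-3-(4-methoxyphenyl)-4H-chromen-4-one, via chalcone 11 (not isolated), via flavanone 12 (not isolated)
Conditions: 10 (1.1 equiv), pyrrolidine (0.5 equiv), DMSO, 60 °C, 6 h; then I2 (0.2 equiv), 120 °C, 3 h; aq Na2S2O3 work-up
Reagents that add atoms: none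
Why: pyrrolidine-mediated Claisen–Schmidt condensation and oxa-Michael closure followed by I2-catalysed dehydrogenation with DMSO as terminal oxidant (one-pot chalcone-to-flavone oxidative cyclisation) builds the second pyranone, and the racemic C2 stereocentre of flavanone 12 is erased in the dehydrogenation.

**Step 6**
Reactants: 13 5,7-bis(benzyloxy)-8-[5-(5,7-bis(benzyloxy)-4-oxo-4H-chromen-2-yl)-2-methoxyphenyl]-3-(4-methoxyphenyl)-4H-chromen-4-one
Product: 14 5,7-dihydroxy-8-[5-(5,7-dihydroxy-4-oxo-4H-chromen-2-yl)-2-methoxyphenyl]-3-(4-methoxyphenyl)-4H-chromen-4-one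
Conditions: H2 (1 atm), Pd/C (10 wt %), THF/MeOH (1:1), rt, 6 h
Reagents that add atoms: none
Why: catalytic hydrogenolysis cleaves the four benzylic C–O bonds while the aryl methyl ethers and the vinylogous-ester C2=C3 bonds of both chromones are inert under these mild conditions, and no stereocentre is present.

**Compound list**
1 | phloroglucinol (benzene-1,3,5-triol) | Oc1cc(O)cc(O)c1 | starting material
2 | 4-methoxyphenylacetic acid | COc1ccc(CC(=O)O)cc1 | starting material
3 | 1-(2,4,6-trihydroxyphenyl)-2-(4-methoxyphenyl)ethan-1-one | COc1ccc(CC(=O)c2c(O)cc(O)cc2O)cc1 | intermediate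
4 | 1-[2,4-bis(benzyloxy)-6-hydroxyphenyl]-2-(4-methoxyphenyl)ethan-1-one | COc1ccc(CC(=O)c2c(O)cc(OCc3ccccc3)cc2OCc2ccccc2)cc1 | intermediate
5 | (5-formyl-2-methoxyphenyl)boronic acid | COc1ccc(C=O)cc1B(O)O | starting material
6 | (5-formyl-2-methoxyphenyl)lead triacetate | COc1ccc(C=O)cc1[Pb](OC(C)=O)(OC(C)=O)OC(C)=O | intermediate
7 | 3-[4,6-bis(benzyloxy)-2-hydroxy-3-[2-(4-methoxyphenyl)acetyl]phenyl]-4-methoxybenzaldehyde | COc1ccc(CC(=O)c2c(O)c(-c3cc(C=O)ccc3OC)c(OCc3ccccc3)cc2OCc2ccccc2)cc1 | intermediate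
8 | (E)-1-[4,6-bis(benzyloxy)-3-(5-formyl-2-methoxyphenyl)-2-hydroxyphenyl]-3-(dimethylamino)-2-(4-methoxyphenyl)prop-2-en-1-one | CN(C)/C=C(/C(=O)c1c(O)c(-c2cc(C=O)ccc2OC)c(OCc2ccccc2)cc1OCc1ccccc1)c1ccc(OC)cc1 | intermediate
9 | 3-[5,7-bis(benzyloxy)-3-(4-methoxyphenyl)-4-oxo-4H-chromen-8-yl]-4-methoxybenzaldehyde | COc1ccc(-c2coc3c(-c4cc(C=O)ccc4OC)c(OCc4ccccc4)cc(OCc4ccccc4)c3c2=O)cc1 | intermediate
10 | 1-[2,4-bis(benzyloxy)-6-hydroxyphenyl]ethan-1-one | CC(=O)c1c(O)cc(OCc2ccccc2)cc1OCc1ccccc1 | starting material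
11 | (E)-1-[2,4-bis(benzyloxy)-6-hydroxyphenyl]-3-{3-[5,7-bis(benzyloxy)-3-(4-methoxyphenyl)-4-oxo-4H-chromen-8-yl]-4-methoxyphenyl}prop-2-en-1-one | COc1ccc(-c2coc3c(-c4cc(/C=C/C(=O)c5c(O)cc(OCc6ccccc6)cc5OCc5ccccc5)ccc4OC)c(OCc4ccccc4)cc(OCc4ccccc4)c3c2=O)cc1 | intermediate
12 | racemic 5,7-bis(benzyloxy)-2-{3-[5,7-bis(benzyloxy)-3-(4-methoxyphenyl)-4-oxo-4H-chromen-8-yl]-4-methoxyphenyl}chroman-4-one | COc1ccc(-c2coc3c(-c4cc(C5CC(=O)c6c(OCc7ccccc7)cc(OCc7ccccc7)cc6O5)ccc4OC)c(OCc4ccccc4)cc(OCc4ccccc4)c3c2=O)cc1 | intermediate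
13 | 5,7-bis(benzyloxy)-8-[5-(5,7-bis(benzyloxy)-4-oxo-4H-chromen-2-yl)-2-methoxyphenyl]-3-(4-methoxyphenyl)-4H-chromen-4-one | COc1ccc(-c2coc3c(-c4cc(-c5cc(=O)c6c(OCc7ccccc7)cc(OCc7ccccc7)cc6o5)ccc4OC)c(OCc4ccccc4)cc(OCc4ccccc4)c3c2=O)cc1 | intermediate
14 | 5,7-dihydroxy-8-[5-(5,7-dihydroxy-4-oxo-4H-chromen-2-yl)-2-methoxyphenyl]-3-(4-methoxyphenyl)-4H-chromen-4-one (CNP0117905.0) | COc1ccc(-c2coc3c(-c4cc(-c5cc(=O)c6c(O)cc(O)cc6o5)ccc4OC)c(O)cc(O)c3c2=O)cc1 | target

**Totals and risks**
Total step count: 6. Longest linear sequence: 6 (1 → 3 → 4 → 7 → 9 → 13 → 14; compounds 2, 5 and 10 are bought).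

The three steps most likely to fail are steps 3, 5 and 6.

Step 3 (ligand coupling). Phenol 4 is chelated to its ketone and carries an acyl group, so exchange onto lead may be slow, and attack at the acyl-bearing ortho carbon could compete. The fallback changes the order of arylation and protection. It sets out from triol 3 and aryllead triacetate 6 (made as in step 3). Triol 3 (2 equiv, pyridine, CHCl3, 40 °C) is arylated through its free, unchelated OH groups at C3/C5, which are equivalent by symmetry, to give 3-[2,4,6-trihydroxy-3-[2-(4-methoxyphenyl)acetyl]phenyl]-4-methoxybenzaldehyde F1. Benzyl bromide (2 equiv) with K2CO3 in DMF should then alkylate the OH para to the acyl group and the less hindered ortho-OH. The OH flanked by both the acyl and the aryl group stays chelated, and the route is rejoined at compound 7. The regiochemistry of this benzylation would have to be confirmed by NOE/HMBC before going on.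

Step 5 (one-pot flavone annulation). The electrophilic C2 of the isoflavone in 9 may be opened by pyrrolidine at 60–120 °C, and the anisaldehyde-type carbonyl is a sluggish aldol acceptor. The fallback builds the flavone before the biaryl bond, so that no isoflavone meets amine or hydroxide. It sets out from acetophenone 10 and phenol 4 and comes back at compound 13. Claisen–Schmidt condensation of 10 with purchased 3-bromo-4-methoxybenzaldehyde (COc1ccc(C=O)cc1Br; KOH, EtOH, rt) gives (E)-1-[2,4-bis(benzyloxy)-6-hydroxyphenyl]-3-(3-bromo-4-methoxyphenyl)prop-2-en-1-one F2. I2 (cat.) in DMSO at 130 °C closes it to 5,7-bis(benzyloxy)-2-(3-bromo-4-methoxyphenyl)-4H-chromen-4-one F3. Stannylation with hexabutylditin and Pd(PPh3)4 in toluene at 110 °C gives 5,7-bis(benzyloxy)-2-[4-methoxy-3-(tributylstannyl)phenyl]-4H-chromen-4-one F4. Tin-to-lead exchange (Pb(OAc)4, cat. Hg(OAc)2, CHCl3, 40 °C) gives [5-(5,7-bis(benzyloxy)-4-oxo-4H-chromen-2-yl)-2-methoxyphenyl]lead triacetate F5 in the flask. This arylates phenol 4 (pyridine, CHCl3, 60 °C) to 5,7-bis(benzyloxy)-2-{3-[4,6-bis(benzyloxy)-2-hydroxy-3-[2-(4-methoxyphenyl)acetyl]phenyl]-4-methoxyphenyl}-4H-chromen-4-one F6. DMF-DMA ring closure under the conditions of step 4 then gives compound 13.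

Step 6 (hydrogenolysis). Sulfur residues from step 5 can poison Pd/C, the tetrabenzyl ether is poorly soluble, and long reaction times risk saturating the chromone C2=C3 bonds. The fallback is a non-reductive Lewis-acid debenzylation that goes from compound 13 directly to compound 14. It uses BCl3 (8 equiv) with pentamethylbenzene as benzyl-cation trap in CH2Cl2 at −78 to −20 °C. This cleaves the aryl benzyl ethers, fastest at the two carbonyl-chelating 5-positions, but not the two non-chelated aryl methyl ethers. No new compound is formed on the way (none F0).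

**Further compounds**
F1 | step 3 | 3-[2,4,6-trihydroxy-3-[2-(4-methoxyphenyl)acetyl]phenyl]-4-methoxybenzaldehyde | COc1ccc(CC(=O)c2c(O)cc(O)c(-c3cc(C=O)ccc3OC)c2O)cc1
F2 | step 5 | (E)-1-[2,4-bis(benzyloxy)-6-hydroxyphenyl]-3-(3-bromo-4-methoxyphenyl)prop-2-en-1-one | COc1ccc(/C=C/C(=O)c2c(O)cc(OCc3ccccc3)cc2OCc2ccccc2)cc1Br
F3 | step 5 | 5,7-bis(benzyloxy)-2-(3-bromo-4-methoxyphenyl)-4H-chromen-4-one | COc1ccc(-c2cc(=O)c3c(OCc4ccccc4)cc(OCc4ccccc4)cc3o2)cc1Br
F4 | step 5 | 5,7-bis(benzyloxy)-2-[4-methoxy-3-(tributylstannyl)phenyl]-4H-chromen-4-one | COc1ccc(-c2cc(=O)c3c(OCc4ccccc4)cc(OCc4ccccc4)cc3o2)cc1[Sn](CCCC)(CCCC)CCCC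
F5 | step 5 | [5-(5,7-bis(benzyloxy)-4-oxo-4H-chromen-2-yl)-2-methoxyphenyl]lead triacetate | COc1ccc(-c2cc(=O)c3c(OCc4ccccc4)cc(OCc4ccccc4)cc3o2)cc1[Pb](OC(C)=O)(OC(C)=O)OC(C)=O
F6 | step 5 | 5,7-bis(benzyloxy)-2-{3-[4,6-bis(benzyloxy)-2-hydroxy-3-[2-(4-methoxyphenyl)acetyl]phenyl]-4-methoxyphenyl}-4H-chromen-4-one | COc1ccc(CC(=O)c2c(O)c(-c3cc(-c4cc(=O)c5c(OCc6ccccc6)cc(OCc6ccccc6)cc5o4)ccc3OC)c(OCc3ccccc3)cc2OCc2ccccc2)cc1
F0 | step 6 | none | none
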